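**Plan**

Numbering of the target (azulene skeleton): C1 (O-angeloyl), C2, C3 (C–OH, isopropyl), C3a (H), C4 (O-aroyl), C5, C6 (methyl)=C7, C8, C8a (methyl).
Retrosynthesis: the two esters are cut last; the five-membered ring is opened at C2–C3 (aldol); the C6=C7 alkene goes back to a C7 ketone and C8–H to an oxygen bridge C4–O–C8; this 8-oxabicyclo[3.2.1]octane is cut at C8–C8a and C4–C3a into 4-methyl-3-oxidopyrylium and 2-methylhex-4-yn-3-one.
Enabling feature: the five ring carbons C4–C8 between the two ring-fusion carbons carry O at one end (C4), a CH2 at the other (C8) and methyl on the middle one (C6); this is the carbon pattern of the oxidopyrylium from 3-methylfurfuryl alcohol, whose ring oxygen stays on C4.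
Forward: furan dearomatisation (Achmatowicz), (5+2) cycloaddition with the ynone (seven-membered ring), conjugate reduction, exo vinyl addition, SmI2 opening of the bridge, enol triflate reduction (C6=C7), Wacker oxidation and aldol closure (five-membered ring), then the esters.
Stereochemistry: C4 from the bridge (absolute sense by lipase resolution); C8a and C3a by exo vinyl addition and exo protonation on the bicycle (this gives the trans fusion); C3 in the aldol; C1 by hydride attack anti to the angular methyl; Z ester from angelic acid.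

Key step: step 5

Remark: 9–14 are racemates and each SMILES shows the enantiomer that is carried on; the methyl-bearing carbon next to the ring ketone in 13–17 forms as a mixture of epimers, is left undefined and becomes sp2 in step 11.
Remark: 16 is taken as a catalogue compound (otherwise one operation from 4-hydroxybenzoic acid: TBSCl, imidazole, then mild carbonate hydrolysis of the silyl ester).

**Route**

Step 1
Reactants: 1 methyl 3-methylfuran-2-carboxylate
Product: 2 (3-methylfuran-2-yl)methanol
Conditions: LiAlH4, Et2O, 0 °C; aqueous NaOH work-up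
Reagents that add atoms: none
Why: LiAlH4 reduction of the furoate ester to the primary alcohol is routine and creates no stereocentre.

Step 2
Reactants: 2 (3-methylfuran-2-yl)methanol
Product: 3 6-hydroxy-4-methyl-2H-pyran-3(6H)-one
Conditions: NBS, NaHCO3, THF/H2O (4:1), 0 °C
Reagents that add atoms: water O
Why: Achmatowicz rearrangement: bromonium-induced hydration opens the furan to a Z-keto-enal that the primary hydroxyl traps as the six-membered hemiacetal, so the furan 3-methyl becomes the 4-methyl of the pyranone; the hemiacetal centre is racemic and is lost in step 5.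

Step 3
Reactants: 3 6-hydroxy-4-methyl-2H-pyran-3(6H)-one
Product: 4 6-acetoxy-4-methyl-2H-pyran-3(6H)-one
Conditions: Ac2O, pyridine, DMAP (cat.), CH2Cl2, 0 °C
Reagents that add atoms: acetic anhydride CC(=O)OC(C)=O
Why: DMAP-catalysed acetylation turns the hemiacetal hydroxyl into the leaving group needed for ylide formation, with no stereochemical consequence.

Step 4
Reactants: 5 N-methoxy-N,2-dimethylpropanamide; 6 prop-1-ynylmagnesium bromide
Product: 7 2-methylhex-4-yn-3-one
Conditions: THF, 0 °C; then 1 M HCl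
Reagents that add atoms: none
Why: Weinreb ketone synthesis: the chelated tetrahedral adduct of the alkynyl Grignard reagent survives until the acid quench, so addition stops at the ynone.

Step 5
Reactants: 4 6-acetoxy-4-methyl-2H-pyran-3(6H)-one; 7 2-methylhex-4-yn-3-one
Product: 9 rac-(1S,5S)-3,7-dimethyl-6-(2-methylpropanoyl)-8-oxabicyclo[3.2.1]octa-3,6-dien-2-one, via 4-methylpyrylium-3-olate 8 (not isolated)
Conditions: 7 (3 equiv), i-Pr2NEt (1.5 equiv, slow addition), MeCN, 60 °C
Reagents that add atoms: none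
Why: The amine removes the acidic H-2 of 4 and acetate leaves from C-6, giving the aromatic 3-oxidopyrylium 8, a cyclic carbonyl ylide whose carbons C-2 to C-6 become C8, C7, C6, C5 and C4 of the target. It adds through its termini C-2 and C-6 across the conjugated triple bond of 7 in a concerted but asynchronous (5+2) cycloaddition, the known oxidopyrylium–alkyne cycloaddition of acetoxypyranone-derived ylides with propiolates and ynones. The seven-membered carbocycle closes in this single (5+2) event (a suprafacial 1,3-dipolar addition of the C–O–C ylide that also closes the 2,5-dihydrofuran ring of the bicycle), and the two new bonds are C8–C8a and C4–C3a of the target. The only new stereocentres are the two bridgeheads, held cis by the one-atom oxygen bridge; with no chiral element present the adduct is racemic and the absolute configuration (C4 of the target) is selected in step 9. The step needs regioselectivity: ylide carbon C-2, the nucleophilic terminus next to the oxido carbon, should bond to the β-carbon of the ynone (the methyl-bearing one) and C-6 to the acyl-bearing carbon, the 6-acyl orientation that acrylates and propiolates give with this ylide. An excess of 7 and slow release of the ylide hold back the competing ylide dimerisation.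

Step 6
Reactants: 9 rac-(1S,5S)-3,7-dimethyl-6-(2-methylpropanoyl)-8-oxabicyclo[3.2.1]octa-3,6-dien-2-one
Product: 11 rac-(1S,5S)-3,7-dimethyl-6-(2-methylpropanoyl)-2-(trimethylsilyloxy)-8-oxabicyclo[3.2.1]octa-2,6-diene, via lithium enolate 10 (not isolated)
Conditions: LiBH(s-Bu)3 (L-Selectride, 1.05 equiv), THF, −78 °C; then TMSCl, −78 → 0 °C
Reagents that add atoms: chlorotrimethylsilane C[Si](C)(C)Cl
Why: conjugate reduction with a bulky trialkylborohydride (as for carvone) attacks the β-unsubstituted, α-methyl bridge enone and not the hindered tetrasubstituted acyl-alkene, and O-silylation of the regiodefined enolate masks this ketone against the Grignard reagent of step 7; no stereocentre is set.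

Step 7
Reactants: 11 rac-(1S,5S)-3,7-dimethyl-6-(2-methylpropanoyl)-2-(trimethylsilyloxy)-8-oxabicyclo[3.2.1]octa-2,6-diene
Product: 13 rac-(1S,5S,6S,7S)-7-ethenyl-3,7-dimethyl-6-(2-methylpropanoyl)-8-oxabicyclo[3.2.1]octan-2-one (7-vinyl exo, 6-acyl endo), via bis-silyl enol ether 12 (not isolated)
Conditions: CH2=CHMgBr (2 equiv), CuBr·SMe2 (20 mol %), TMSCl, THF, −78 °C; then 1 M HCl, THF, 0 °C
Reagents that add atoms: vinylmagnesium bromide C=C[Mg]Br
Why: copper-catalysed, TMSCl-accelerated conjugate addition of the Grignard reagent to the strained acyl-alkene should deliver vinyl to C-7 from the exo face (the side of the one-atom oxygen bridge), setting the quaternary centre with methyl endo, while the enolate is silylated before it can expel the bridge oxygen, and hydrolysis should protonate C-6 from the same exo face so that the acyl group ends endo and trans to vinyl.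

Step 8
Reactants: 13 rac-(1S,5S,6S,7S)-7-ethenyl-3,7-dimethyl-6-(2-methylpropanoyl)-8-oxabicyclo[3.2.1]octan-2-one
Product: 14 rac-(4S,5S,6S)-6-ethenyl-4-hydroxy-2,6-dimethyl-5-(2-methylpropanoyl)cycloheptan-1-one
Conditions: SmI2 (2.5 equiv), THF/MeOH, −78 °C
Reagents that add atoms: none
Why: SmI2 reduction of an α-alkoxy ketone: only the bridgehead C1–O bond is α to the carbonyl, so the bridge opens there, the former C-1 becomes CH2 (C8 of the target) and the oxygen stays as a secondary hydroxyl on the other bridgehead with its configuration unchanged.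

Step 9
Reactants: 14 rac-(4S,5S,6S)-6-ethenyl-4-hydroxy-2,6-dimethyl-5-(2-methylpropanoyl)cycloheptan-1-one
Product: 15 (4S,5S,6S)-6-ethenyl-4-hydroxy-2,6-dimethyl-5-(2-methylpropanoyl)cycloheptan-1-one
Conditions: Candida antarctica lipase B (immobilised), vinyl acetate, MTBE, 30 °C, run to slightly beyond half conversion; chromatography
Reagents that add atoms: none
Why: lipase-catalysed kinetic resolution by transesterification: by the empirical large/medium size rule for lipases (large group C-5 with the acyl branch, medium group the C-3 methylene) the enzyme should acetylate the (4R)-carbinol and leave the (4S)-alcohol 15, which is separated from the acetate.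

Step 10
Reactants: 15 (4S,5S,6S)-6-ethenyl-4-hydroxy-2,6-dimethyl-5-(2-methylpropanoyl)cycloheptan-1-one; 16 4-[(tert-butyldimethylsilyl)oxy]benzoic acid
Product: 17 (1S,2S,3S)-3-ethenyl-3,6-dimethyl-2-(2-methylpropanoyl)-5-oxocycloheptyl 4-[(tert-butyldimethylsilyl)oxy]benzoate
Conditions: DCC, DMAP (cat.), CH2Cl2, 0 °C → rt
Reagents that add atoms: none
Why: Steglich esterification of the secondary hydroxyl installs the protected 4-hydroxybenzoate with retention at C4 and removes the free hydroxyl before the triflation.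

Step 11
Reactants: 17 (1S,2S,3S)-3-ethenyl-3,6-dimethyl-2-(2-methylpropanoyl)-5-oxocycloheptyl 4-[(tert-butyldimethylsilyl)oxy]benzoate
Product: 18 (1S,6S,7S)-6-ethenyl-3,6-dimethyl-7-(2-methylpropanoyl)-4-(trifluoromethylsulfonyloxy)cyclohept-3-en-1-yl 4-[(tert-butyldimethylsilyl)oxy]benzoate
Conditions: Tf2O, 2,6-di-tert-butyl-4-methylpyridine, CH2Cl2, 0 °C → rt
Reagents that add atoms: trifluoromethanesulfonic anhydride O=S(=O)(OS(=O)(=O)C(F)(F)F)C(F)(F)F
Why: enol triflate formation with Tf2O and a hindered pyridine under equilibrating conditions should favour the more substituted enol triflate (toward the methyl-bearing carbon, the other α-carbon being neopentylic), while the isopropyl ketone with two hindered tertiary α-positions reacts far more slowly; the epimeric centre disappears here.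

Step 12
Reactants: 18 (1S,6S,7S)-6-ethenyl-3,6-dimethyl-7-(2-methylpropanoyl)-4-(trifluoromethylsulfonyloxy)cyclohept-3-en-1-yl 4-[(tert-butyldimethylsilyl)oxy]benzoate
Product: 19 (1S,6S,7S)-6-ethenyl-3,6-dimethyl-7-(2-methylpropanoyl)cyclohept-3-en-1-yl 4-[(tert-butyldimethylsilyl)oxy]benzoate
Conditions: Pd(OAc)2 (5 mol %), PPh3, HCO2H, Bu3N, DMF, 60 °C
Reagents that add atoms: none
Why: palladium-catalysed formate reduction of the alkenyl triflate (oxidative addition to zerovalent palladium, formate exchange, decarboxylation, reductive elimination) replaces OTf by H without moving the double bond, giving the trisubstituted C6=C7 alkene of the target.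

Step 13
Reactants: 19 (1S,6S,7S)-6-ethenyl-3,6-dimethyl-7-(2-methylpropanoyl)cyclohept-3-en-1-yl 4-[(tert-butyldimethylsilyl)oxy]benzoate
Product: 20 (1S,6R,7S)-6-acetyl-3,6-dimethyl-7-(2-methylpropanoyl)cyclohept-3-en-1-yl 4-[(tert-butyldimethylsilyl)oxy]benzoate
Conditions: PdCl2 (10 mol %), CuCl (30 mol %), O2 (1 atm), DMF/H2O (7:1), rt
Reagents that add atoms: water O
Why: Tsuji–Wacker oxidation: Markovnikov hydroxypalladation of the monosubstituted vinyl group gives the methyl ketone, while the trisubstituted ring alkene is inert and the quaternary centre has no allylic hydrogen to isomerise.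

Step 14
Reactants: 20 (1S,6R,7S)-6-acetyl-3,6-dimethyl-7-(2-methylpropanoyl)cyclohept-3-en-1-yl 4-[(tert-butyldimethylsilyl)oxy]benzoate
Product: 21 (3R,3aS,4S,8aR)-3-hydroxy-6,8a-dimethyl-1-oxo-3-(propan-2-yl)-1,2,3,3a,4,5,8,8a-octahydroazulen-4-yl 4-[(tert-butyldimethylsilyl)oxy]benzoate
Conditions: LiN(SiMe3)2 (1.1 equiv), THF, −78 °C; AcOH quench at −78 °C
Reagents that add atoms: none
Why: kinetic deprotonation of the methyl ketone (the only unhindered α-hydrogens) and intramolecular aldol addition to the isopropyl ketone close the five-membered ring with the trans fusion dictated by the trans acyl groups, and the tertiary carbinol should form with isopropyl cis to H-3a, away from C-4 and from the angular methyl.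

Step 15
Reactants: 21 (3R,3aS,4S,8aR)-3-hydroxy-6,8a-dimethyl-1-oxo-3-(propan-2-yl)-1,2,3,3a,4,5,8,8a-octahydroazulen-4-yl 4-[(tert-butyldimethylsilyl)oxy]benzoate
Product: 22 (1R,3R,3aS,4S,8aR)-1,3-dihydroxy-6,8a-dimethyl-3-(propan-2-yl)-1,2,3,3a,4,5,8,8a-octahydroazulen-4-yl 4-[(tert-butyldimethylsilyl)oxy]benzoate
Conditions: NaBH4, CeCl3·7H2O, MeOH, −40 °C
Reagents that add atoms: none
Why: Luche-type NaBH4 reduction: hydride should approach the cyclopentanone from the face opposite the adjacent angular methyl (as in 17-keto steroids), giving the C1 hydroxyl cis to that methyl, while the aryl ester is inert.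

Step 16
Reactants: 22 (1R,3R,3aS,4S,8aR)-1,3-dihydroxy-6,8a-dimethyl-3-(propan-2-yl)-1,2,3,3a,4,5,8,8a-octahydroazulen-4-yl 4-[(tert-butyldimethylsilyl)oxy]benzoate; 23 angelic acid
Product: 24 (1R,3R,3aS,4S,8aR)-4-({4-[(tert-butyldimethylsilyl)oxy]benzoyl}oxy)-3-hydroxy-6,8a-dimethyl-3-(propan-2-yl)-1,2,3,3a,4,5,8,8a-octahydroazulen-1-yl (2Z)-2-methylbut-2-enoate
Conditions: 23, 2,4,6-trichlorobenzoyl chloride, Et3N, toluene, rt; then 22, 80 °C
Reagents that add atoms: none
Why: Yamaguchi esterification through the mixed 2,4,6-trichlorobenzoic anhydride, conditions known to transfer the angeloyl group without Z to E isomerisation; only the secondary hydroxyl reacts, the tertiary one being too hindered.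

Step 17
Reactants: 24 (1R,3R,3aS,4S,8aR)-4-({4-[(tert-butyldimethylsilyl)oxy]benzoyl}oxy)-3-hydroxy-6,8a-dimethyl-3-(propan-2-yl)-1,2,3,3a,4,5,8,8a-octahydroazulen-1-yl (2Z)-2-methylbut-2-enoate
Product: 25 (1R,3R,3aS,4S,8aR)-3-hydroxy-4-[(4-hydroxybenzoyl)oxy]-6,8a-dimethyl-3-(propan-2-yl)-1,2,3,3a,4,5,8,8a-octahydroazulen-1-yl (2Z)-2-methylbut-2-enoate (target)
Conditions: Bu4NF, AcOH, THF, 0 °C
Reagents that add atoms: none
Why: fluoride cleaves the aryl silyl ether, and buffering with acetic acid protects the two esters; no stereocentre is touched.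

**Compound list**

1 | methyl 3-methylfuran-2-carboxylate | COC(=O)c1occc1C | starting material
2 | (3-methylfuran-2-yl)methanol | OCc1occc1C | intermediate
3 | 6-hydroxy-4-methyl-2H-pyran-3(6H)-one (racemic hemiacetal) | CC1=CC(O)OCC1=O | intermediate
4 | 6-acetoxy-4-methyl-2H-pyran-3(6H)-one (racemic) | CC(=O)OC1C=C(C)C(=O)CO1 | intermediate
5 | N-methoxy-N,2-dimethylpropanamide | CC(C)C(=O)N(C)OC | starting material
6 | prop-1-ynylmagnesium bromide | CC#C[Mg]Br | starting material
7 | 2-methylhex-4-yn-3-one | CC#CC(=O)C(C)C | intermediate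
8 | 4-methylpyrylium-3-olate (not isolated) | Cc1cc[o+]cc1[O-] | intermediate
9 | rac-(1S,5S)-3,7-dimethyl-6-(2-methylpropanoyl)-8-oxabicyclo[3.2.1]octa-3,6-dien-2-one | CC(C)C(=O)C1=C(C)[C@H]2C(=O)C(C)=C[C@@H]1O2 | intermediate
10 | lithium 3,7-dimethyl-6-(2-methylpropanoyl)-8-oxabicyclo[3.2.1]octa-2,6-dien-2-olate (racemic, not isolated) | [Li+].CC(C)C(=O)C1=C(C)[C@H]2C([O-])=C(C)C[C@@H]1O2 | intermediate
11 | rac-(1S,5S)-3,7-dimethyl-6-(2-methylpropanoyl)-2-(trimethylsilyloxy)-8-oxabicyclo[3.2.1]octa-2,6-diene | CC(C)C(=O)C1=C(C)[C@H]2C(O[Si](C)(C)C)=C(C)C[C@@H]1O2 | intermediate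
12 | bis-silyl enol ether of 13: 7-exo-ethenyl-3,7-dimethyl-6-[2-methyl-1-(trimethylsilyloxy)propylidene]-2-(trimethylsilyloxy)-8-oxabicyclo[3.2.1]oct-2-ene (racemic, not isolated) | CC(C)C(O[Si](C)(C)C)=C1[C@@H]2CC(C)=C(O[Si](C)(C)C)[C@@H](O2)[C@@]1(C)C=C | intermediate
13 | rac-(1S,5S,6S,7S)-7-ethenyl-3,7-dimethyl-6-(2-methylpropanoyl)-8-oxabicyclo[3.2.1]octan-2-one (7-vinyl exo, 7-methyl endo, 6-acyl endo; C-3 epimers) | CC(C)C(=O)[C@@H]1[C@@H]2CC(C)C(=O)[C@@H](O2)[C@@]1(C)C=C | intermediate
14 | rac-(4S,5S,6S)-6-ethenyl-4-hydroxy-2,6-dimethyl-5-(2-methylpropanoyl)cycloheptan-1-one (C-2 epimers) | CC(C)C(=O)[C@@H]1[C@@H](O)CC(C)C(=O)C[C@@]1(C)C=C | intermediate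
15 | (4S,5S,6S)-6-ethenyl-4-hydroxy-2,6-dimethyl-5-(2-methylpropanoyl)cycloheptan-1-one (single enantiomer; C-2 epimers) | CC(C)C(=O)[C@@H]1[C@@H](O)CC(C)C(=O)C[C@@]1(C)C=C | intermediate
16 | 4-[(tert-butyldimethylsilyl)oxy]benzoic acid | CC(C)(C)[Si](C)(C)Oc1ccc(cc1)C(=O)O | starting material
17 | (1S,2S,3S)-3-ethenyl-3,6-dimethyl-2-(2-methylpropanoyl)-5-oxocycloheptyl 4-[(tert-butyldimethylsilyl)oxy]benzoate (C-6 epimers) | CC(C)C(=O)[C@@H]1[C@@H](OC(=O)c2ccc(O[Si](C)(C)C(C)(C)C)cc2)CC(C)C(=O)C[C@@]1(C)C=C | intermediate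
18 | (1S,6S,7S)-6-ethenyl-3,6-dimethyl-7-(2-methylpropanoyl)-4-(trifluoromethylsulfonyloxy)cyclohept-3-en-1-yl 4-[(tert-butyldimethylsilyl)oxy]benzoate | CC(C)C(=O)[C@@H]1[C@@H](OC(=O)c2ccc(O[Si](C)(C)C(C)(C)C)cc2)CC(C)=C(OS(=O)(=O)C(F)(F)F)C[C@@]1(C)C=C | intermediate
19 | (1S,6S,7S)-6-ethenyl-3,6-dimethyl-7-(2-methylpropanoyl)cyclohept-3-en-1-yl 4-[(tert-butyldimethylsilyl)oxy]benzoate | CC(C)C(=O)[C@@H]1[C@@H](OC(=O)c2ccc(O[Si](C)(C)C(C)(C)C)cc2)CC(C)=CC[C@@]1(C)C=C | intermediate
20 | (1S,6R,7S)-6-acetyl-3,6-dimethyl-7-(2-methylpropanoyl)cyclohept-3-en-1-yl 4-[(tert-butyldimethylsilyl)oxy]benzoate | CC(C)C(=O)[C@@H]1[C@@H](OC(=O)c2ccc(O[Si](C)(C)C(C)(C)C)cc2)CC(C)=CC[C@@]1(C)C(C)=O | intermediate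
21 | (3R,3aS,4S,8aR)-3-hydroxy-6,8a-dimethyl-1-oxo-3-(propan-2-yl)-1,2,3,3a,4,5,8,8a-octahydroazulen-4-yl 4-[(tert-butyldimethylsilyl)oxy]benzoate | O=C1C[C@@](O)(C(C)C)[C@@H]2[C@@H](OC(=O)c3ccc(O[Si](C)(C)C(C)(C)C)cc3)CC(C)=CC[C@]21C | intermediate
22 | (1R,3R,3aS,4S,8aR)-1,3-dihydroxy-6,8a-dimethyl-3-(propan-2-yl)-1,2,3,3a,4,5,8,8a-octahydroazulen-4-yl 4-[(tert-butyldimethylsilyl)oxy]benzoate | O[C@@H]1C[C@@](O)(C(C)C)[C@@H]2[C@@H](OC(=O)c3ccc(O[Si](C)(C)C(C)(C)C)cc3)CC(C)=CC[C@]21C | intermediate
23 | angelic acid, (2Z)-2-methylbut-2-enoic acid | C/C=C(/C)C(=O)O | starting material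
24 | (1R,3R,3aS,4S,8aR)-4-({4-[(tert-butyldimethylsilyl)oxy]benzoyl}oxy)-3-hydroxy-6,8a-dimethyl-3-(propan-2-yl)-1,2,3,3a,4,5,8,8a-octahydroazulen-1-yl (2Z)-2-methylbut-2-enoate | C/C=C(/C)C(=O)O[C@@H]1C[C@@](O)(C(C)C)[C@@H]2[C@@H](OC(=O)c3ccc(O[Si](C)(C)C(C)(C)C)cc3)CC(C)=CC[C@]21C | intermediate
25 | (1R,3R,3aS,4S,8aR)-3-hydroxy-4-[(4-hydroxybenzoyl)oxy]-6,8a-dimethyl-3-(propan-2-yl)-1,2,3,3a,4,5,8,8a-octahydroazulen-1-yl (2Z)-2-methylbut-2-enoate | C/C=C(/C)C(=O)O[C@@H]1C[C@@](O)(C(C)C)[C@@H]2[C@@H](OC(=O)c3ccc(O)cc3)CC(C)=CC[C@]21C | target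

**Step count and risks**

Total step count: 17. Longest linear sequence: 16 steps (from 1 through steps 1–3 and 5–17; step 4 is the side branch).

The three steps most likely to fail:

1. Step 5. The ylide may dimerise faster than it adds to the internal ynone, and the methyl-bearing alkyne carbon may fail to take the position next to the ring ketone (loss of regiocontrol). Fallback from 4, rejoining at 9: the ynone is replaced by its allenyl ketone isomer, whose unsubstituted central carbon is the strongest electrophilic site. Zinc-mediated Barbier reaction of propargyl bromide with 2-methylpropanal (THF/aq. NH4Cl) should give 2-methylhex-5-yn-3-ol F1. Dess–Martin oxidation followed by brief Et3N treatment should give, by propargyl to allenyl isomerisation, 5-methylhexa-1,2-dien-4-one F2. The ylide released from 4 (i-Pr2NEt, MeCN) should add across the conjugated 2,3-double bond of F2 to give rac-(1S,5S)-3-methyl-7-methylidene-6-(2-methylpropanoyl)-8-oxabicyclo[3.2.1]oct-3-en-2-one F3. DBU in CH2Cl2 then moves the exocyclic double bond into conjugation with the ketone, which gives 9.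

2. Step 7. Addition at the fully substituted alkene carbon may be slow, so that attack elsewhere or loss of the bridge oxygen from the enolate competes, and protonation may occur from the endo face (erosion of the trans relationship). Fallback from 11, rejoining at 13: the two-carbon unit is brought in by conjugate alkynylation with a diethylalkynylalane, which reacts through a cyclic transition state with the s-cis acyl-alkene and needs no copper. Et2AlC≡CSiMe3 (from ethynyltrimethylsilane, n-BuLi and Et2AlCl) in Et2O/hexane, then 1 M HCl, should give the 7-exo-(trimethylsilylethynyl) analogue of 13 F4. Bu4NF/AcOH should give the 7-exo-ethynyl analogue of 13 F5. Partial hydrogenation (H2, Pd/CaCO3 poisoned with Pb(OAc)2, quinoline) then gives 13.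

3. Step 14. Under the basic conditions the 4-acyloxy group may be lost by β-elimination, the acyl group may migrate to the new tertiary alkoxide, or enolisation may occur on the isopropyl side. Fallback from 20, rejoining at 21: a Lewis-acid aldol in place of the enolate aldol. TMSOTf/Et3N (CH2Cl2, −20 °C) should convert the methyl ketone into the trimethylsilyl enol ether of 20 F6. TiCl4 (CH2Cl2, −78 °C) should then effect the intramolecular Mukaiyama aldol addition to the isopropyl ketone, and aqueous work-up gives 21.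

**Further compounds**

F1 | step 5 | 2-methylhex-5-yn-3-ol | CC(C)C(O)CC#C
F2 | step 5 | 5-methylhexa-1,2-dien-4-one | CC(C)C(=O)C=C=C
F3 | step 5 | rac-(1S,5S)-3-methyl-7-methylidene-6-(2-methylpropanoyl)-8-oxabicyclo[3.2.1]oct-3-en-2-one (C-6 epimers) | CC(C)C(=O)C1C(=C)[C@H]2C(=O)C(C)=C[C@@H]1O2
F4 | step 7 | 7-exo-(trimethylsilylethynyl) analogue of 13 (racemic) | CC(C)C(=O)[C@@H]1[C@@H]2CC(C)C(=O)[C@@H](O2)[C@@]1(C)C#C[Si](C)(C)C
F5 | step 7 | 7-exo-ethynyl analogue of 13 (racemic) | CC(C)C(=O)[C@@H]1[C@@H]2CC(C)C(=O)[C@@H](O2)[C@@]1(C)C#C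
F6 | step 14 | trimethylsilyl enol ether of the methyl ketone of 20 | CC(C)C(=O)[C@@H]1[C@@H](OC(=O)c2ccc(O[Si](C)(C)C(C)(C)C)cc2)CC(C)=CC[C@@]1(C)C(=C)O[Si](C)(C)C
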